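**Plan**

- Retrosynthesis: after removal of two methoxymethyl ethers and one silyl ether, the isocoumarin is cut at the lactone bond O2–C1 and at C3–C4. This is possible because C4 is a benzylic carbon ortho to the ester carbonyl C1 and C3 is an acyl-level carbon carrying the dienyl chain; the pieces are a 2-methylbenzoate and a dienoyl N-methoxy-N-methylamide.
- The amide is cut at its C4=C5 double bond (vinylogous Horner–Wadsworth–Emmons) to an oxolane-2-carbaldehyde. The oxolane is cut at O1–C2 to a hydroxy epoxide, and this goes back to vinylmagnesium bromide and the aldehyde from methyl (S)-3-hydroxybutanoate.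
- Forward: the oxolane ring closes first (step 6), the chain is extended to the dienamide (step 10), the chlorinated arene is made separately (steps 11–12), the pyranone ring of the isocoumarin closes last (step 13), and deprotection ends the route.
- Stereochemistry: C5 of the oxolane comes from the chiral pool. C3 and C2 come from a tartrate-controlled Sharpless epoxidation that accepts only the (3R) allylic alcohol and gives the erythro epoxide, followed by inversion at C2 in the ring closure (all-cis ring). One E alkene comes with the phosphonate, the other from the E-selective olefination.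

Key step: step 13

Remark: the Grignard addition of step 3 is not expected to be diastereoselective; C3 is selected in step 4, which epoxidises only the (3R) epimer, and the recovered (3S) epimer can be inverted (Mitsunobu) and returned.

**Route**

Step 1
Reactants: 1 methyl (3S)-3-hydroxybutanoate
Product: 2 methyl (3S)-3-[(triethylsilyl)oxy]butanoate
Conditions: Et3SiCl, imidazole, CH2Cl2, 0 °C → rt
Reagents that add atoms: chlorotriethylsilane, CC[Si](Cl)(CC)CC
Why: Silylation of a secondary alcohol with a chlorosilane and imidazole is routine, leaves the stereocentre (the future C5 of the oxolane) untouched, and the triethylsilyl ether is chosen because mild acid will later cleave it in the presence of a tert-butyldimethylsilyl ether.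

Step 2
Reactants: 2 methyl (3S)-3-[(triethylsilyl)oxy]butanoate
Product: 3 (3S)-3-[(triethylsilyl)oxy]butanal
Conditions: i-Bu2AlH (1.05 equiv), CH2Cl2, −78 °C; aq KNaC4H4O6
Reagents that add atoms: none
Why: Partial reduction of an ester with i-Bu2AlH at −78 °C stops at the aldehyde because the tetrahedral aluminium hemiacetal persists until the aqueous work-up, and no base is present that could eliminate the β-silyloxy group.

Step 3
Reactants: 3 (3S)-3-[(triethylsilyl)oxy]butanal
Product: 4 (5S)-5-[(triethylsilyl)oxy]hex-1-en-3-ol (both C3 epimers)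
Conditions: CH2=CHMgBr, THF, −78 °C; aq NH4Cl
Reagents that add atoms: vinylmagnesium bromide, C=C[Mg]Br
Why: Grignard 1,2-addition to the aldehyde forms the C3–vinyl bond; induction from the β-silyloxy centre is expected to be weak, so both C3 epimers are carried on and the C3 configuration is selected in step 4 instead of being set here.

Step 4
Reactants: 4 (5S)-5-[(triethylsilyl)oxy]hex-1-en-3-ol (both C3 epimers)
Product: 5 (1R,3S)-1-[(2S)-oxiran-2-yl]-3-[(triethylsilyl)oxy]butan-1-ol
Conditions: Ti(Oi-Pr)4 (0.2 equiv), diisopropyl D-(−)-tartrate [(2S,3S), 0.25 equiv], t-BuOOH (0.6 equiv based on 4), 4 Å molecular sieves, CH2Cl2, −20 °C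
Reagents that add atoms: tert-butyl hydroperoxide, CC(C)(C)OO
Why: Sharpless asymmetric epoxidation run as a kinetic resolution: with the D-(−)-tartrate the (3R) allylic alcohol is the fast-reacting epimer and is epoxidised on the face that gives the erythro epoxy alcohol, so reagent control fixes C3 as R and creates the epoxide carbon as S, while the slow (3S) epimer stays behind as the allylic alcohol and is removed by chromatography.

Step 5
Reactants: 5 (1R,3S)-1-[(2S)-oxiran-2-yl]-3-[(triethylsilyl)oxy]butan-1-ol
Product: 6 tert-butyl(dimethyl){[(1R,3S)-1-[(2S)-oxiran-2-yl]-3-[(triethylsilyl)oxy]butyl]oxy}silane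
Conditions: t-BuMe2SiCl, imidazole, DMF, rt
Reagents that add atoms: tert-butyl(chloro)dimethylsilane, CC(C)(C)[Si](C)(C)Cl
Why: Silylation of the secondary alcohol (chlorosilane, imidazole) under neutral conditions installs the robust silyl ether that the oxolane keeps to the end, and neither the epoxide nor the triethylsilyl ether is affected.

Step 6
Reactants: 6 tert-butyl(dimethyl){[(1R,3S)-1-[(2S)-oxiran-2-yl]-3-[(triethylsilyl)oxy]butyl]oxy}silane
Product: 8 [(2R,3R,5S)-3-{[tert-butyl(dimethyl)silyl]oxy}-5-methyloxolan-2-yl]methanol, via hydroxy epoxide 7 (not isolated)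
Conditions: camphorsulfonic acid (0.1 equiv), CH2Cl2/MeOH (5:1), 0 °C → rt
Reagents that add atoms: none
Why: Acid-catalysed methanolysis cleaves the triethylsilyl ether much faster than the tert-butyldimethylsilyl ether, and the freed C5 hydroxyl then opens the protonated epoxide at its internal carbon in a 5-exo-tet SN2 ring closure (intramolecular epoxide opening) with inversion, which turns the (S) epoxide carbon into C2 (R) and places the C2, C3 and C5 substituents all cis.

Step 7
Reactants: 8 [(2R,3R,5S)-3-{[tert-butyl(dimethyl)silyl]oxy}-5-methyloxolan-2-yl]methanol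
Product: 9 (2S,3R,5S)-3-{[tert-butyl(dimethyl)silyl]oxy}-5-methyloxolane-2-carbaldehyde
Conditions: Dess–Martin periodinane, CH2Cl2, 0 °C → rt; aq NaHCO3/Na2S2O3
Reagents that add atoms: none
Why: Dess–Martin oxidation converts the primary alcohol into the aldehyde without base, so the configurationally labile 2,3-cis α-alkoxy aldehyde should keep its C2 configuration and is used directly in step 10.

Step 8
Reactants: 10 (2E)-4-bromobut-2-enoic acid
Product: 12 (2E)-4-bromo-N-methoxy-N-methylbut-2-enamide, via acid chloride 11 (not isolated)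
Conditions: (COCl)2, DMF (cat.), CH2Cl2, 0 °C → rt; then MeNHOMe·HCl, 2,6-lutidine, CH2Cl2, −20 → 0 °C
Reagents that add atoms: N,O-dimethylhydroxylamine hydrochloride, CNOC.Cl
Why: Acid chloride formation with oxalyl chloride followed by N-acylation of N,O-dimethylhydroxylamine (amide formation) is standard, and the low temperature, the hindered base and the exact stoichiometry keep the allylic bromide from being displaced.

Step 9
Reactants: 12 (2E)-4-bromo-N-methoxy-N-methylbut-2-enamide
Product: 13 diethyl [(2E)-4-[methoxy(methyl)amino]-4-oxobut-2-en-1-yl]phosphonate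
Conditions: P(OEt)3 (neat), 110 °C
Reagents that add atoms: triethyl phosphite, CCOP(OCC)OCC
Why: Michaelis–Arbuzov reaction of the primary allylic bromide with triethyl phosphite, driven by loss of volatile bromoethane, gives the γ-phosphono crotonamide with the E double bond intact.

Step 10
Reactants: 9 (2S,3R,5S)-3-{[tert-butyl(dimethyl)silyl]oxy}-5-methyloxolane-2-carbaldehyde; 13 diethyl [(2E)-4-[methoxy(methyl)amino]-4-oxobut-2-en-1-yl]phosphonate
Product: 14 (2E,4E)-5-[(2R,3R,5S)-3-{[tert-butyl(dimethyl)silyl]oxy}-5-methyloxolan-2-yl]-N-methoxy-N-methylpenta-2,4-dienamide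
Conditions: 13 (1.3 equiv), LiN(SiMe3)2 (1.25 equiv), THF, −78 °C; then 9, −78 → 0 °C
Reagents that add atoms: none
Why: Vinylogous Horner–Wadsworth–Emmons olefination: the lithiated phosphonate reacts through its phosphorus-bearing carbon and the stabilised anion forms the new C4=C5 bond with E geometry while C2=C3 stays E, and the low temperature together with a slight excess of phosphonate over base limits epimerisation at the α-alkoxy carbon and β-elimination of the silyloxy group.

Step 11
Reactants: 15 methyl 2,4-dihydroxy-6-methylbenzoate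
Product: 16 methyl 3-chloro-4,6-dihydroxy-2-methylbenzoate
Conditions: SO2Cl2 (1.05 equiv), Et2O, 0 °C → rt
Reagents that add atoms: sulfuryl chloride, O=S(=O)(Cl)Cl
Why: Electrophilic aromatic chlorination with sulfuryl chloride is expected to favour the ring position ortho to the 4-hydroxyl and para to the hydrogen-bonded 2-hydroxyl, which is the position next to the methyl group, and any regioisomer or dichloride is removed by crystallisation or chromatography.

Step 12
Reactants: 16 methyl 3-chloro-4,6-dihydroxy-2-methylbenzoate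
Product: 17 methyl 3-chloro-4,6-bis(methoxymethoxy)-2-methylbenzoate
Conditions: NaH (2.5 equiv), MeOCH2Cl (2.5 equiv), DMF, 0 °C → rt
Reagents that add atoms: chloromethyl methyl ether, COCCl
Why: O-Alkylation of both phenoxides (Williamson ether synthesis; NaH is needed for the hydrogen-bonded hydroxyl ortho to the ester) with chloromethyl methyl ether gives acetal ethers that tolerate LiN(i-Pr)2 and are removed by acid at the end.

Step 13
Reactants: 17 methyl 3-chloro-4,6-bis(methoxymethoxy)-2-methylbenzoate; 14 (2E,4E)-5-[(2R,3R,5S)-3-{[tert-butyl(dimethyl)silyl]oxy}-5-methyloxolan-2-yl]-N-methoxy-N-methylpenta-2,4-dienamide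
Product: 19 3-[(1E,3E)-4-[(2R,3R,5S)-3-{[tert-butyl(dimethyl)silyl]oxy}-5-methyloxolan-2-yl]buta-1,3-dien-1-yl]-5-chloro-6,8-bis(methoxymethoxy)-1H-isochromen-1-one, via keto ester 18 (not isolated)
Conditions: 17 (1.5 equiv), LiN(i-Pr)2 (1.5 equiv), THF, −78 °C; then 14 (1.0 equiv), −78 °C, short contact time; aq NH4Cl; crude 18, DBU (0.2 equiv), toluene, rt → 40 °C
Reagents that add atoms: none
Why: LiN(i-Pr)2 deprotonates the methyl group ortho to the ester of 17 (lateral lithiation), and the benzylic anion, stabilised as an extended ester enolate, adds to the amide carbonyl of 14 to give a chelated lithium hemiaminal that survives until the quench, so ketone 18 is released only on work-up and cannot be attacked a second time; this forms C3–C4. Catalytic DBU then enolises the benzylic ketone and the enol oxygen attacks the neighbouring methyl ester in a 6-exo-trig acyl substitution that expels methanol and closes the lactone ring, forming O2–C1. The closest known reaction type is the lateral lithiation of ortho-toluates followed by acylation with esters or N-methoxy-N-methylamides and enol lactonisation to 3-substituted isocoumarins. No stereocentre is created, and the three stereocentres of the oxolane lie outside the reacting carbanion and enolate. The step needs carbonyl addition to beat 1,4- and 1,6-addition to the dienoyl unit, which the lithium counter-ion, the chelating amide, the alkyl-substituted diene terminus and a short contact time at −78 °C should secure. It also needs deprotonation at the methyl group instead of the ring, which the ortho ester ensures, and the chlorine has no ortho hydrogen, so no aryne can form.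

Step 14
Reactants: 19 3-[(1E,3E)-4-[(2R,3R,5S)-3-{[tert-butyl(dimethyl)silyl]oxy}-5-methyloxolan-2-yl]buta-1,3-dien-1-yl]-5-chloro-6,8-bis(methoxymethoxy)-1H-isochromen-1-one
Product: 20 5-chloro-6,8-dihydroxy-3-[(1E,3E)-4-[(2R,3R,5S)-3-hydroxy-5-methyloxolan-2-yl]buta-1,3-dien-1-yl]-1H-isochromen-1-one
Conditions: HCl (1.25 M in MeOH), 0 °C → rt
Reagents that add atoms: none
Why: Acid-catalysed acetal exchange with methanol cleaves both aryl methoxymethyl ethers and acid-catalysed methanolysis removes the secondary silyl ether in the same pot (global deprotection), the temperature being kept low because the C2–O bond of the oxolane is allylic to the diene.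

**Compound list**

1 | methyl (3S)-3-hydroxybutanoate | C[C@H](O)CC(=O)OC | starting material
2 | methyl (3S)-3-[(triethylsilyl)oxy]butanoate | C[C@H](O[Si](CC)(CC)CC)CC(=O)OC | intermediate
3 | (3S)-3-[(triethylsilyl)oxy]butanal | C[C@H](O[Si](CC)(CC)CC)CC=O | intermediate
4 | (5S)-5-[(triethylsilyl)oxy]hex-1-en-3-ol (both C3 epimers) | C[C@H](O[Si](CC)(CC)CC)CC(O)C=C | intermediate
5 | (1R,3S)-1-[(2S)-oxiran-2-yl]-3-[(triethylsilyl)oxy]butan-1-ol | C[C@H](O[Si](CC)(CC)CC)C[C@@H](O)[C@@H]1CO1 | intermediate
6 | tert-butyl(dimethyl){[(1R,3S)-1-[(2S)-oxiran-2-yl]-3-[(triethylsilyl)oxy]butyl]oxy}silane | C[C@H](O[Si](CC)(CC)CC)C[C@@H](O[Si](C)(C)C(C)(C)C)[C@@H]1CO1 | intermediate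
7 | (2S,4R)-4-{[tert-butyl(dimethyl)silyl]oxy}-4-[(2S)-oxiran-2-yl]butan-2-ol | C[C@H](O)C[C@@H](O[Si](C)(C)C(C)(C)C)[C@@H]1CO1 | intermediate (not isolated)
8 | [(2R,3R,5S)-3-{[tert-butyl(dimethyl)silyl]oxy}-5-methyloxolan-2-yl]methanol | C[C@H]1C[C@@H](O[Si](C)(C)C(C)(C)C)[C@@H](CO)O1 | intermediate
9 | (2S,3R,5S)-3-{[tert-butyl(dimethyl)silyl]oxy}-5-methyloxolane-2-carbaldehyde | C[C@H]1C[C@@H](O[Si](C)(C)C(C)(C)C)[C@@H](C=O)O1 | intermediate
10 | (2E)-4-bromobut-2-enoic acid | OC(=O)/C=C/CBr | starting material
11 | (2E)-4-bromobut-2-enoyl chloride | ClC(=O)/C=C/CBr | intermediate (not isolated)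
12 | (2E)-4-bromo-N-methoxy-N-methylbut-2-enamide | CON(C)C(=O)/C=C/CBr | intermediate
13 | diethyl [(2E)-4-[methoxy(methyl)amino]-4-oxobut-2-en-1-yl]phosphonate | CCOP(=O)(OCC)C/C=C/C(=O)N(C)OC | intermediate
14 | (2E,4E)-5-[(2R,3R,5S)-3-{[tert-butyl(dimethyl)silyl]oxy}-5-methyloxolan-2-yl]-N-methoxy-N-methylpenta-2,4-dienamide | C[C@H]1C[C@@H](O[Si](C)(C)C(C)(C)C)[C@@H](/C=C/C=C/C(=O)N(C)OC)O1 | intermediate
15 | methyl 2,4-dihydroxy-6-methylbenzoate | COC(=O)c1c(C)cc(O)cc1O | starting material
16 | methyl 3-chloro-4,6-dihydroxy-2-methylbenzoate | COC(=O)c1c(C)c(Cl)c(O)cc1O | intermediate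
17 | methyl 3-chloro-4,6-bis(methoxymethoxy)-2-methylbenzoate | COC(=O)c1c(C)c(Cl)c(OCOC)cc1OCOC | intermediate
18 | methyl 2-[(3E,5E)-6-[(2R,3R,5S)-3-{[tert-butyl(dimethyl)silyl]oxy}-5-methyloxolan-2-yl]-2-oxohexa-3,5-dien-1-yl]-3-chloro-4,6-bis(methoxymethoxy)benzoate | C[C@H]1C[C@@H](O[Si](C)(C)C(C)(C)C)[C@@H](/C=C/C=C/C(=O)Cc2c(Cl)c(OCOC)cc(OCOC)c2C(=O)OC)O1 | intermediate (not isolated)
19 | 3-[(1E,3E)-4-[(2R,3R,5S)-3-{[tert-butyl(dimethyl)silyl]oxy}-5-methyloxolan-2-yl]buta-1,3-dien-1-yl]-5-chloro-6,8-bis(methoxymethoxy)-1H-isochromen-1-one | C[C@H]1C[C@@H](O[Si](C)(C)C(C)(C)C)[C@@H](/C=C/C=C/c2cc3c(Cl)c(OCOC)cc(OCOC)c3c(=O)o2)O1 | intermediate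
20 | 5-chloro-6,8-dihydroxy-3-[(1E,3E)-4-[(2R,3R,5S)-3-hydroxy-5-methyloxolan-2-yl]buta-1,3-dien-1-yl]-1H-isochromen-1-one | C[C@H]1C[C@@H](O)[C@@H](/C=C/C=C/c2cc3c(Cl)c(O)cc(O)c3c(=O)o2)O1 | target

**Step count**

Total: 14 steps. Longest linear sequence: 10 steps (steps 1–7, 10, 13, 14).

**Steps most likely to fail**

Step 13. The delocalised benzylic anion may add to the β or δ carbon of the dienoyl amide faster than to its carbonyl, or the ketone may not lactonise cleanly. The fallback moves the electrophile to the aldehyde oxidation level, where organolithium reagents add at the carbonyl. It sets out from 14: reduction with i-Bu2AlH (THF, −78 °C) would give (2E,4E)-5-[(2R,3R,5S)-3-{[tert-butyl(dimethyl)silyl]oxy}-5-methyloxolan-2-yl]penta-2,4-dienal F1. The anion of 17 (LiN(i-Pr)2, THF, −78 °C) is added to it and the mixture is quenched cold with AcOH, so that the adduct stays as the open hydroxy ester methyl 2-[(3E,5E)-6-[(2R,3R,5S)-3-{[tert-butyl(dimethyl)silyl]oxy}-5-methyloxolan-2-yl]-2-hydroxyhexa-3,5-dien-1-yl]-3-chloro-4,6-bis(methoxymethoxy)benzoate F2 (both carbinol epimers, which does not matter). Oxidation of this dienylic alcohol with activated MnO2 (CH2Cl2, rt) would give keto ester 18, and DBU as in step 13 brings the route back at 19.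

Step 10. The phosphonate anion may deprotonate the aldehyde at C2, which would scramble the 2,3-cis relationship or expel the silyloxy group. The fallback replaces the basic olefination by a non-basic one followed by a palladium-catalysed coupling. It sets out from 9: Takai iodo-olefination (CrCl2, CHI3, THF, 0 °C) would give tert-butyl{[(2R,3R,5S)-2-[(E)-2-iodoethenyl]-5-methyloxolan-3-yl]oxy}dimethylsilane F3. A Heck reaction of this vinyl iodide with commercial N-methoxy-N-methylprop-2-enamide (Pd(OAc)2, K2CO3, n-Bu4NCl, DMF, rt) returns to the route at 14.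

Step 14. Protonation of the oxolane oxygen may ionise the allylic C2–O bond (epimerisation at C2, solvolysis or migration of the diene) while the less labile 6-O-methoxymethyl ether is still being cleaved. The fallback uses phenol protection that leaves under neutral palladium catalysis and removes the silyl ether with fluoride. It sets out from 16: allyl bromide and K2CO3 (DMF, 60 °C) would give methyl 3-chloro-2-methyl-4,6-bis(prop-2-en-1-yloxy)benzoate F4. Lithiation and acylation with 14 as in step 13 would give methyl 2-[(3E,5E)-6-[(2R,3R,5S)-3-{[tert-butyl(dimethyl)silyl]oxy}-5-methyloxolan-2-yl]-2-oxohexa-3,5-dien-1-yl]-3-chloro-4,6-bis(prop-2-en-1-yloxy)benzoate F5, which DBU closes to 3-[(1E,3E)-4-[(2R,3R,5S)-3-{[tert-butyl(dimethyl)silyl]oxy}-5-methyloxolan-2-yl]buta-1,3-dien-1-yl]-5-chloro-6,8-bis(prop-2-en-1-yloxy)-1H-isochromen-1-one F6. Pd(PPh3)4 with morpholine (THF, rt) removes both allyl groups to give 3-[(1E,3E)-4-[(2R,3R,5S)-3-{[tert-butyl(dimethyl)silyl]oxy}-5-methyloxolan-2-yl]buta-1,3-dien-1-yl]-5-chloro-6,8-dihydroxy-1H-isochromen-1-one F7, and Bu4NF buffered with AcOH (THF, 0 °C → rt) returns to the route at 20.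

Further compounds
F1 | step 13 | (2E,4E)-5-[(2R,3R,5S)-3-{[tert-butyl(dimethyl)silyl]oxy}-5-methyloxolan-2-yl]penta-2,4-dienal | C[C@H]1C[C@@H](O[Si](C)(C)C(C)(C)C)[C@@H](/C=C/C=C/C=O)O1
F2 | step 13 | methyl 2-[(3E,5E)-6-[(2R,3R,5S)-3-{[tert-butyl(dimethyl)silyl]oxy}-5-methyloxolan-2-yl]-2-hydroxyhexa-3,5-dien-1-yl]-3-chloro-4,6-bis(methoxymethoxy)benzoate | C[C@H]1C[C@@H](O[Si](C)(C)C(C)(C)C)[C@@H](/C=C/C=C/C(O)Cc2c(Cl)c(OCOC)cc(OCOC)c2C(=O)OC)O1
F3 | step 10 | tert-butyl{[(2R,3R,5S)-2-[(E)-2-iodoethenyl]-5-methyloxolan-3-yl]oxy}dimethylsilane | C[C@H]1C[C@@H](O[Si](C)(C)C(C)(C)C)[C@@H](/C=C/I)O1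
F4 | step 14 | methyl 3-chloro-2-methyl-4,6-bis(prop-2-en-1-yloxy)benzoate | COC(=O)c1c(C)c(Cl)c(OCC=C)cc1OCC=C
F5 | step 14 | methyl 2-[(3E,5E)-6-[(2R,3R,5S)-3-{[tert-butyl(dimethyl)silyl]oxy}-5-methyloxolan-2-yl]-2-oxohexa-3,5-dien-1-yl]-3-chloro-4,6-bis(prop-2-en-1-yloxy)benzoate | C[C@H]1C[C@@H](O[Si](C)(C)C(C)(C)C)[C@@H](/C=C/C=C/C(=O)Cc2c(Cl)c(OCC=C)cc(OCC=C)c2C(=O)OC)O1
F6 | step 14 | 3-[(1E,3E)-4-[(2R,3R,5S)-3-{[tert-butyl(dimethyl)silyl]oxy}-5-methyloxolan-2-yl]buta-1,3-dien-1-yl]-5-chloro-6,8-bis(prop-2-en-1-yloxy)-1H-isochromen-1-one | C[C@H]1C[C@@H](O[Si](C)(C)C(C)(C)C)[C@@H](/C=C/C=C/c2cc3c(Cl)c(OCC=C)cc(OCC=C)c3c(=O)o2)O1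
F7 | step 14 | 3-[(1E,3E)-4-[(2R,3R,5S)-3-{[tert-butyl(dimethyl)silyl]oxy}-5-methyloxolan-2-yl]buta-1,3-dien-1-yl]-5-chloro-6,8-dihydroxy-1H-isochromen-1-one | C[C@H]1C[C@@H](O[Si](C)(C)C(C)(C)C)[C@@H](/C=C/C=C/c2cc3c(Cl)c(O)cc(O)c3c(=O)o2)O1
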